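## Analysis of the target

Target 29 is a sesquilignan built from two oxygen heterocycles. A 3,7-dioxabicyclo[3.3.0]octane (furofuran; atoms C1, C2, O3, C4, C5, C6, O7, C8; ring A holds O3, ring B holds O7) carries a 4-hydroxy-3,5-dimethoxyphenyl (syringyl) ring on C6, and its C2 is bonded to C5' of a 7'-methoxy-2',3'-dihydrobenzofuran that bears a 4-hydroxy-3-methoxyphenyl (guaiacyl) ring on C2' and a hydroxymethyl group on C3'. There are six stereocentres in two clusters: 1R,2S,5R,6S in the bicycle (rings cis-fused, H1 and H5 cis, both aryl groups on the convex face, so that H1/H2 and H5/H6 are trans) and 2'S,3'S in the dihydrobenzofuran, where the aryl and hydroxymethyl groups are cis. The benzene ring between the clusters insulates them, so each needs its own source of absolute configuration. The cis-dihydrobenzofuran is the less stable isomer, because ionisation of the C2'–O1' bond or enolisation of any carbonyl precursor at C3' leads to trans. The sensitive groups are three benzylic C–O bonds (C2–O3, C6–O7, C2'–O1'), each para to an oxygen donor and therefore open to acid ionisation and to hydrogenolysis, and two free phenols that can form quinone methides. The bicycle is unsymmetrical, which rules out dimerisation of one phenylpropanoid, and its four contiguous centres must be set in a molecule that also holds the fragile cis ring. The strategy rests on one feature: C4 is an unsubstituted CH2 between O3 and the bridgehead C5, and C6, next to C5, is a benzylic carbon bonded to O7 that can carry positive charge, so ring A can be closed by bonding a one-carbon oxocarbenium carbon on O3 to C5 of a C5=C6 styrene and ring B by capture of the C6 cation by O7.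

## Retrosynthetic reasoning

29 ⇒ 28 ⇒ 27 ⇒ 26. Only protecting groups are removed: the benzyl ether on the syringyl oxygen (28 → 29), the silyl ether on the C3' hydroxymethyl group (27 → 28) and the methanesulfonate on the guaiacyl oxygen (26 → 27). The three groups have different jobs. The benzyl ether keeps the syringyl ring a donor, which the key step needs at C6. The sulfonate makes the guaiacyl ring a non-donor, which protects the C2'–O1' bond from ionisation. The silyl ether masks the one alcohol that takes no part in ring formation. Forward, the removals must avoid acid and must not leave a phenoxide para to a benzylic ether for long.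

26 ⇒ 23. The bonds C4–C5 and C6–O7 are cut. C4 is chosen because it has no substituent: taking it away as a one-carbon electrophile on O3 costs no stereocentre and leaves the open-chain compound 23, whose only chain stereocentres are C1 and C2. These are the two centres of an aldol product; the rest of 23 is a styrene (C5=C6) and a protected primary alcohol (C8–O7). Forward, one cationic cascade (through 24 and 25) must form two rings, two bonds and the centres C5 and C6. It has to ionise the acetal C–O bond on O3 and not the benzylic C2–O3 bond, bond C4 to C5 and not to C6, and end with the ring fusion cis and the syringyl group exo.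

23 ⇒ 22 ⇒ 21 ⇒ 20. The acetal on O3 (22 → 23), the silyl group on O7 (21 → 22) and the primary alcohol itself (20 → 21, reductive removal of the acyl auxiliary) are taken back in turn. The two oxygens must carry different groups: with the one-carbon acetal on O7 the same cascade would close the second ring through the C2 oxygen and give the 2,4-diaryl isomer of the bicycle. The order reduction, silylation, acetalisation keeps the base-sensitive α-centre of the imide away from amine bases and lets the primary alcohol be told from the secondary one by size alone.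

20 ⇒ 18 + 12. The C1–C2 bond is cut as an aldol bond between the chiral imide 18 and aldehyde 12. This is the most convergent cut: it divides the molecule into halves of similar size, creates both chain stereocentres in one step and places the C5=C6 styrene on C1 as the vinylogous part of the enolate. The forward reaction must give the syn isomer with 2S,3S configuration; auxiliary 16 is relied on for this, and the distant centres of 12 have no influence.

18 ⇒ 15 + 16, 15 ⇒ 14 ⇒ 13. The imide is cut at the N–acyl bond, acid 15 at the C5=C6 double bond (olefination of aldehyde 14 with a three-carbon ylide that already carries the carboxylate), and 14 at the benzyl ether of syringaldehyde 13. The olefination must be E-selective and must leave the double bond in the β,γ-position.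

12 ⇒ 11 ⇒ 10 ⇒ 9. The silyl ether (11 → 12), the aldehyde (10 → 11) and the two alcohols (9 → 10) are traced back to diester 9. Carrying both C5' and the C3' carbon as methyl esters means that no aldehyde has to pass through the organozinc coupling, the diazo transfer and the carbenoid step. The price is one chemoselective oxidation, which relies on the benzylic nature of the C5' alcohol.

9 ⇒ 8. The C2'–C3' bond is cut to aryldiazoacetate 8: a carbenoid at the future C3' inserts into a C–H bond of the benzylic ether CH2 that becomes C2'. No other disconnection of this ring gives the cis isomer under kinetic control; closures through a C2' cation or any equilibration at C3' end at trans. Placed here, on a small achiral arene, the insertion has only one activated C–H bond within reach. Forward, a chiral dirhodium carboxylate must set both centres, cis and in the 2S,3R sense.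

8 ⇒ 7 ⇒ 6 ⇒ 5 + 3, 5 ⇒ 4, 3 ⇒ 2 ⇒ 1. The diazo group goes back to the CH2 of aryl acetate 7, the acetate unit to aryl iodide 6 (cross-coupling with a zinc ester enolate), the benzylic ether to phenol 5 and alcohol 3, the iodine to methyl vanillate 4, and 3 to vanillin 1 by reduction and sulfonylation. The methanesulfonate is thus present from the first step, and the iodine marks the one position ortho to the phenol where the acetate unit is needed.

## Alternatives that were turned down

Alternative 1: Late carbenoid C–H insertion.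
- Disconnection: the C2'–C3' bond of the dihydrobenzofuran is cut last, in a molecule that already contains the complete furofuran. The precursor is aryldiazoacetate A1, whose phenolic oxygen carries the 4-benzyloxy-3-methoxybenzyl group.
- Forward key step: Rh2(PTTL)4, dirhodium tetrakis[N-phthaloyl-tert-leucinate] (divalent rhodium), as the enantiomer that leads to the 2'S,3'R product, decomposes A1; the carbenoid carbon inserts into the O–CH2–aryl C–H bond and gives the cis ester A2.
- For it: cis geometry and absolute configuration at C2'/C3' come from the catalyst alone. The fragile cis ring is made after every Lewis-acidic operation and never has to survive one; on this point the alternative is stronger than the chosen route.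
- Against it: the disconnection does not say how the four contiguous centres of the bicycle are made, so a second key step is still needed. A1 offers the carbenoid further hydridic C–H bonds (C2–H and C6–H, both benzylic and α to oxygen, and two OCH2 groups) and ether oxygens for ylide formation, in a late and valuable intermediate. The catalyst meets a chiral substrate, so matched and mismatched pairing cannot be excluded. A2 carries an electron-rich benzyloxyaryl group on C2', so its cis ring is acid-labile during the ester reduction and the two hydrogenolyses that remain.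
- Comparison: the chosen route uses the same insertion, but at step 7 on a small achiral arene with a single reachable C–H bond. In exchange for the late ring formation it offers what Alternative 1 leaves open, a one-step construction of the bicycle. Step counts after the insertion are similar.

Alternative 2: Conjugate addition–aldol on a chiral butenolide.
- Disconnection: C5–C6 and C1–C2 are cut around a four-carbon lactone that supplies C8, C1, C5 and C4.
- Forward key step: the 2-lithio derivative of dithiane A4 adds to the β-carbon of butenolide A3 on the face away from the menthyloxy group, and the lactone enolate is trapped with aldehyde A5 to give the trans,trans-lactone A6.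
- For it: three components are joined in one flask, the C1/C5 relationship follows from simple induction on a ring, the chiral controller is cheap, and each operation has close analogy in lignan chemistry. In precedent this alternative is stronger than the chosen route.
- Against it: C6 arrives as a dithioketal and C4 as an acetal, so dithiane hydrolysis, ketone reduction, reduction of lactone and acetal, and an acid-promoted double ring closure must follow. C2 is not controlled in the aldol and C6 not in the ketone reduction; both are left to equilibration through benzylic cations in the final acid step. That acid also meets the cis-dihydrobenzofuran, which in A6 carries a donor aryl group on C2'.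
- Comparison: four to five steps from A6 to the protected bicycle stand against one step from 23 to 26. The chosen route fixes C2 by the auxiliary and needs no ionising acid once the rings exist. Because its chemistry is documented, this sequence, in the mesylate series, is kept as the fallback for the key step.

Alternative 3: Double oxidative cycloetherification.
- Disconnection: both benzylic C–O bonds of the bicycle (C2–O3 and C6–O7) are cut, leading back to the dibenzylbutanediol A7.
- Forward key step: DDQ removes hydride from each 4-hydroxybenzyl carbon of A7, and the hydroxymethyl group on the neighbouring stereocentre adds to the resulting electrophilic benzylic carbon; two such events give (+)-medioresinol A8.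
- For it: no protecting groups, and a very short, biomimetic route to the bicycle from a diol with only two stereocentres. In step economy for the bicycle it is stronger than the chosen route.
- Against it: A8 is not the target skeleton, since its guaiacyl ring lacks the whole dihydrobenzofuran. A C6–C3 unit would have to be grafted afterwards onto the carbon ortho to the guaiacyl phenol. Oxidative phenol coupling does this with formation of the trans ring, without control of absolute configuration at C2'/C3' and in competition with the syringyl phenol. In the key step each oxidised benzylic carbon can also be attacked by the other electron-rich arene (six-membered carbocycle), and the product phenols remain oxidisable.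
- Comparison: the alternative solves the easier half and leaves the cis-dihydrobenzofuran, the hardest stereochemical element, unsolved. The chosen route makes this ring first under catalyst control and designs the bicycle-forming step around its survival.

Key step: step 18

## Remarks before the steps

Assumption: for the substrates of step 7 and its fallback, Rh2(S-PTTL)4 is taken to give the (2R,3S) cis ester, so the (R)-catalyst is used; should the first run show the opposite sense, the catalyst enantiomer is exchanged and nothing else changes.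

Abbreviations in names:
- DBF = the (2S,3S)-3-{[tert-butyl(dimethyl)silyl]oxymethyl}-7-methoxy-2-[3-methoxy-4-(methylsulfonyloxy)phenyl]-2,3-dihydro-1-benzofuran-5-yl group.
- Syr(Bn) = the 4-(benzyloxy)-3,5-dimethoxyphenyl group.

## Route

Step 1
Reactants: 1 vanillin (4-hydroxy-3-methoxybenzaldehyde)
Product: 2 4-formyl-2-methoxyphenyl methanesulfonate
Conditions: MsCl, Et3N, CH2Cl2, 0 °C
Reagents that add atoms: methanesulfonyl chloride, CS(=O)(=O)Cl
Why: Base-mediated O-sulfonylation of the phenol; the mesylate turns the para oxygen into a non-donor for all later steps and is stable to hydride, Lewis acid and mild base.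

Step 2
Reactants: 2 4-formyl-2-methoxyphenyl methanesulfonate
Product: 3 4-(hydroxymethyl)-2-methoxyphenyl methanesulfonate
Conditions: NaBH4, MeOH, 0 °C
Reagents that add atoms: none
Why: Chemoselective hydride reduction of the aldehyde; aryl sulfonates are inert to NaBH4.

Step 3
Reactants: 4 methyl vanillate (methyl 4-hydroxy-3-methoxybenzoate)
Product: 5 methyl 4-hydroxy-3-iodo-5-methoxybenzoate
Conditions: N-iodosuccinimide, CF3CO2H (cat.), MeCN, rt
Reagents that add atoms: N-iodosuccinimide, O=C1CCC(=O)N1I
Why: Electrophilic aromatic iodination at the only free position ortho to the phenol; the para position is blocked by the ester.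

Step 4
Reactants: 5 methyl 4-hydroxy-3-iodo-5-methoxybenzoate; 3 4-(hydroxymethyl)-2-methoxyphenyl methanesulfonate
Product: 6 methyl 3-iodo-5-methoxy-4-{[3-methoxy-4-(methylsulfonyloxy)phenyl]methoxy}benzoate
Conditions: PPh3, diisopropyl azodicarboxylate, THF, 0 °C to rt
Reagents that add atoms: none
Why: Mitsunobu etherification of an acidic phenol with a primary benzylic alcohol under neutral conditions; no stereocentre is involved and the benzylic halide need not be made.

Step 5
Reactants: 6 methyl 3-iodo-5-methoxy-4-{[3-methoxy-4-(methylsulfonyloxy)phenyl]methoxy}benzoate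
Product: 7 methyl 3-methoxy-5-(2-methoxy-2-oxoethyl)-4-{[3-methoxy-4-(methylsulfonyloxy)phenyl]methoxy}benzoate
Conditions: BrZnCH2CO2Me (from BrCH2CO2Me and Zn, THF), Pd(dba)2 (2 mol%), P(t-Bu)3 (2 mol%), THF, rt
Reagents that add atoms: bromo(2-methoxy-2-oxoethyl)zinc, COC(=O)C[Zn]Br
Why: Negishi coupling of an aryl iodide with a Reformatsky reagent; oxidative addition to C–I is far faster than to the aryl mesylate at room temperature, and the zinc enolate does not add to the benzoate ester.

Step 6
Reactants: 7 methyl 3-methoxy-5-(2-methoxy-2-oxoethyl)-4-{[3-methoxy-4-(methylsulfonyloxy)phenyl]methoxy}benzoate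
Product: 8 methyl 3-(1-diazo-2-methoxy-2-oxoethyl)-5-methoxy-4-{[3-methoxy-4-(methylsulfonyloxy)phenyl]methoxy}benzoate
Conditions: 4-acetamidobenzenesulfonyl azide, DBU, MeCN, 0 °C to rt
Reagents that add atoms: 4-acetamidobenzenesulfonyl azide, CC(=O)Nc1ccc(cc1)S(=O)(=O)N=[N+]=[N-]
Why: Regitz diazo transfer to the aryl acetate CH2, the only position acidic enough for the amidine base.

Step 7
Reactants: 8 methyl 3-(1-diazo-2-methoxy-2-oxoethyl)-5-methoxy-4-{[3-methoxy-4-(methylsulfonyloxy)phenyl]methoxy}benzoate
Product: 9 dimethyl (2S,3R)-7-methoxy-2-[3-methoxy-4-(methylsulfonyloxy)phenyl]-2,3-dihydro-1-benzofuran-3,5-dicarboxylate (2,3-cis)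
Conditions: Rh2(R-PTTL)4, dirhodium tetrakis[N-phthaloyl-(R)-tert-leucinate] (1 mol%), toluene, −60 °C
Reagents that add atoms: none
Why: Intramolecular 1,5 C–H insertion of a donor/acceptor rhodium carbenoid into the ArO–CH2–Ar bond, a known route to cis-2-aryl-2,3-dihydrobenzofuran-3-carboxylates with phthalimido amino-acid dirhodium carboxylates. The chiral catalyst sets C2' and C3' together in the concerted insertion, cis under kinetic control, and the low temperature keeps the cis ester from epimerising at C3'.

Step 8
Reactants: 9 dimethyl (2S,3R)-7-methoxy-2-[3-methoxy-4-(methylsulfonyloxy)phenyl]-2,3-dihydro-1-benzofuran-3,5-dicarboxylate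
Product: 10 4-[(2S,3S)-3,5-bis(hydroxymethyl)-7-methoxy-2,3-dihydro-1-benzofuran-2-yl]-2-methoxyphenyl methanesulfonate
Conditions: i-Bu2AlH (6 equiv), CH2Cl2, −78 to −20 °C; aq. KNaC4H4O6
Reagents that add atoms: none
Why: Exhaustive ester reduction; hydride delivery at low temperature is faster than enolisation, so the epimerisable C3' centre becomes a configurationally stable CH2OH carbon (the descriptor changes to S by priority only), and the aryl mesylate is tolerated.

Step 9
Reactants: 10 4-[(2S,3S)-3,5-bis(hydroxymethyl)-7-methoxy-2,3-dihydro-1-benzofuran-2-yl]-2-methoxyphenyl methanesulfonate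
Product: 11 4-[(2S,3S)-5-formyl-3-(hydroxymethyl)-7-methoxy-2,3-dihydro-1-benzofuran-2-yl]-2-methoxyphenyl methanesulfonate
Conditions: MnO2 (activated), CH2Cl2, rt
Reagents that add atoms: none
Why: MnO2 oxidises the benzylic alcohol only; the aliphatic primary alcohol is not touched.

Step 10
Reactants: 11 4-[(2S,3S)-5-formyl-3-(hydroxymethyl)-7-methoxy-2,3-dihydro-1-benzofuran-2-yl]-2-methoxyphenyl methanesulfonate
Product: 12 4-[(2S,3S)-3-{[tert-butyl(dimethyl)silyl]oxymethyl}-5-formyl-7-methoxy-2,3-dihydro-1-benzofuran-2-yl]-2-methoxyphenyl methanesulfonate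
Conditions: TBSCl, imidazole, DMF, rt
Reagents that add atoms: tert-butyl(chloro)dimethylsilane, CC(C)(C)[Si](C)(C)Cl
Why: Standard silylation of a primary alcohol; the aldehyde and the mesylate are inert.

Step 11
Reactants: 13 syringaldehyde (4-hydroxy-3,5-dimethoxybenzaldehyde)
Product: 14 4-(benzyloxy)-3,5-dimethoxybenzaldehyde
Conditions: BnBr, K2CO3, DMF, 60 °C
Reagents that add atoms: benzyl bromide, BrCc1ccccc1
Why: Williamson benzylation of the phenol; the benzyl ether keeps this ring electron-rich for the key step.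

Step 12
Reactants: 14 4-(benzyloxy)-3,5-dimethoxybenzaldehyde
Product: 15 (E)-4-[4-(benzyloxy)-3,5-dimethoxyphenyl]but-3-enoic acid
Conditions: Ph3P(CH2CH2CO2H)Br, NaN(SiMe3)2 (2.1 equiv), THF, −78 °C to rt; aq. HCl
Reagents that add atoms: (2-carboxyethyl)triphenylphosphonium bromide, OC(=O)CC[P+](c1ccccc1)(c1ccccc1)c1ccccc1.[Br-]
Why: Wittig olefination with the carboxylate-bearing ylide, which gives (E)-β,γ-unsaturated acids with aromatic aldehydes; the double bond stays in the styrene position because it is conjugated with the arene.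

Step 13
Reactants: 15 (E)-4-[4-(benzyloxy)-3,5-dimethoxyphenyl]but-3-enoic acid; 16 (S)-4-benzyl-1,3-oxazolidin-2-one
Product: 18 (S)-4-benzyl-3-{(E)-4-[4-(benzyloxy)-3,5-dimethoxyphenyl]but-3-enoyl}-1,3-oxazolidin-2-one, via mixed pivalic anhydride 17 (not isolated)
Conditions: t-BuCOCl, Et3N, THF, −20 °C; then 16, LiCl, −20 °C to rt
Reagents that add atoms: none
Why: N-acylation of the oxazolidinone through the mixed anhydride (LiCl/Et3N variant), mild enough to leave the β,γ-alkene in place.

Step 14
Reactants: 18 (S)-4-benzyl-3-{(E)-4-[4-(benzyloxy)-3,5-dimethoxyphenyl]but-3-enoyl}-1,3-oxazolidin-2-one; 12 4-[(2S,3S)-3-{[tert-butyl(dimethyl)silyl]oxymethyl}-5-formyl-7-methoxy-2,3-dihydro-1-benzofuran-2-yl]-2-methoxyphenyl methanesulfonate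
Product: 20 (4S)-4-benzyl-3-[(2S,3S)-2-{(E)-2-[Syr(Bn)]ethenyl}-3-hydroxy-3-(DBF)propanoyl]-1,3-oxazolidin-2-one, via boron dienolate 19 (not isolated)
Conditions: Bu2BOTf, i-Pr2NEt, CH2Cl2, −78 to 0 °C; 12, −78 to 0 °C; pH 7 buffer, MeOH, H2O2, 0 °C
Reagents that add atoms: none
Why: Evans syn aldol reaction; the (Z)-boron dienolate 19 reacts at its α-carbon through a Zimmerman–Traxler chair, and the (S)-benzyl group of the auxiliary shields one enolate face. This gives the syn adduct with 2S,3S configuration, which are C1 and C2 of the bicycle.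

Step 15
Reactants: 20 (4S)-4-benzyl-3-[(2S,3S)-2-{(E)-2-[Syr(Bn)]ethenyl}-3-hydroxy-3-(DBF)propanoyl]-1,3-oxazolidin-2-one
Product: 21 (1S,2R)-2-{(E)-2-[Syr(Bn)]ethenyl}-1-(DBF)propane-1,3-diol
Conditions: LiBH4, MeOH (1 equiv), THF, 0 °C
Reagents that add atoms: none
Why: Reductive cleavage of the N-acyl oxazolidinone to the primary alcohol with release of 16; done before any protection so that the α-centre (allylic and α to the carbonyl) is not exposed to base as the imide.

Step 16
Reactants: 21 (1S,2R)-2-{(E)-2-[Syr(Bn)]ethenyl}-1-(DBF)propane-1,3-diol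
Product: 22 (1S,2R,3E)-2-{[tert-butyl(dimethyl)silyl]oxymethyl}-4-[Syr(Bn)]-1-(DBF)but-3-en-1-ol
Conditions: TBSCl (1.05 equiv), imidazole, CH2Cl2, 0 °C
Reagents that add atoms: tert-butyl(chloro)dimethylsilane, CC(C)(C)[Si](C)(C)Cl
Why: Selective silylation of the primary alcohol over the hindered secondary benzylic one; the silyl ether oxygen is the later O7.

Step 17
Reactants: 22 (1S,2R,3E)-2-{[tert-butyl(dimethyl)silyl]oxymethyl}-4-[Syr(Bn)]-1-(DBF)but-3-en-1-ol
Product: 23 (1S,2R,3E)-2-{[tert-butyl(dimethyl)silyl]oxymethyl}-1-(methoxymethoxy)-4-[Syr(Bn)]-1-(DBF)but-3-ene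
Conditions: MOMCl, i-Pr2NEt, Bu4NI (cat.), CH2Cl2, 0 °C to rt
Reagents that add atoms: chloromethyl methyl ether, COCCl
Why: O-alkylation of the remaining secondary alcohol to the MOM ether, which places the latent C4 on O3 only.

Step 18
Reactants: 23 (1S,2R,3E)-2-{[tert-butyl(dimethyl)silyl]oxymethyl}-1-(methoxymethoxy)-4-[Syr(Bn)]-1-(DBF)but-3-ene
Product: 26 (1R,2S,5R,6S)-2-(DBF)-6-[Syr(Bn)]-3,7-dioxabicyclo[3.3.0]octane, via oxocarbenium ion 24 (not isolated), via benzylic cation 25 (not isolated)
Conditions: SnCl4 (1.5 equiv), 2,6-di-tert-butyl-4-methylpyridine, CH2Cl2, −78 °C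
Reagents that add atoms: none
Why: Proposed new method: SnCl4 binds the terminal methoxy oxygen of the acetal and removes methoxide, leaving the alkoxymethyl oxocarbenium ion 24 on O3; its carbon C4 adds to the styrene at C5, the Markovnikov position, so that ring A (O3–C4–C5–C1–C2) closes five-membered with the alkene outside the ring (5-exo-trig) and the charge passes to C6 as the 4-benzyloxy-3,5-dimethoxybenzyl cation 25. The oxygen of the C8 silyl ether then attacks C6 and closes ring B (C6–O7–C8–C1–C5), again a five-membered closure onto a trigonal carbon whose π partner, the aryl ring, stays outside the ring (5-exo), and chloride takes the silyl group from the silyloxonium ion. The closest known reactions are Prins cyclisations started from alkoxymethyl ethers with SnCl4, Prins closures of (E)-styryl homoallylic alcohols to tetrahydrofurans through the benzylic cation, and Prins bicyclisations ended by a tethered oxygen nucleophile; their combination on a MOM ether with a silyl ether as terminator is the untested part. C5 is controlled by C1 through the ring fusion: only the cation with C6 and C8 cis on ring A can be captured, because a trans-fused bicyclo[3.3.0]octane is out of reach, and the trans cation can return to 24 by fragmentation. C6 is set in the closure of ring B, where the aryl group takes the convex face anti to C4, the less hindered approach; C1 and C2 come unchanged from the aldol. The step needs site selectivity between the two oxygens, secured by placing the ionisable acetal on O3 only and the silyl ether on O7; regioselectivity for C4–C5 over C4–C6, secured by the polarisation of the styrene; and inertness of the C2'–O1' bond, secured by the para mesyloxy group, which cannot stabilise a cation at C2'.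

Step 19
Reactants: 26 (1R,2S,5R,6S)-2-(DBF)-6-[Syr(Bn)]-3,7-dioxabicyclo[3.3.0]octane
Product: 27 (1R,2S,5R,6S)-6-[Syr(Bn)]-2-[(2S,3S)-3-{[tert-butyl(dimethyl)silyl]oxymethyl}-2-(4-hydroxy-3-methoxyphenyl)-7-methoxy-2,3-dihydro-1-benzofuran-5-yl]-3,7-dioxabicyclo[3.3.0]octane
Conditions: LiN(i-Pr)2 (4 equiv), THF, −78 to 0 °C; aq. NH4Cl
Reagents that add atoms: none
Why: Known cleavage of aryl methanesulfonates by amide base: deprotonation of the S-methyl group and loss of sulfene release the phenoxide at low temperature. Silyl and benzyl ethers are inert, no stereocentre is touched, and the cold, short exposure keeps the phenoxide from opening the C2'–O1' bond.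

Step 20
Reactants: 27 (1R,2S,5R,6S)-6-[Syr(Bn)]-2-[(2S,3S)-3-{[tert-butyl(dimethyl)silyl]oxymethyl}-2-(4-hydroxy-3-methoxyphenyl)-7-methoxy-2,3-dihydro-1-benzofuran-5-yl]-3,7-dioxabicyclo[3.3.0]octane
Product: 28 (1R,2S,5R,6S)-6-[Syr(Bn)]-2-[(2S,3S)-2-(4-hydroxy-3-methoxyphenyl)-3-(hydroxymethyl)-7-methoxy-2,3-dihydro-1-benzofuran-5-yl]-3,7-dioxabicyclo[3.3.0]octane
Conditions: Bu4NF, AcOH, THF, rt
Reagents that add atoms: none
Why: Fluoride desilylation of the primary silyl ether, buffered with acetic acid so that the phenol is not held as a phenoxide para to the benzylic C2'–O1' bond.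

Step 21
Reactants: 28 (1R,2S,5R,6S)-6-[Syr(Bn)]-2-[(2S,3S)-2-(4-hydroxy-3-methoxyphenyl)-3-(hydroxymethyl)-7-methoxy-2,3-dihydro-1-benzofuran-5-yl]-3,7-dioxabicyclo[3.3.0]octane
Product: 29 (1R,2S,5R,6S)-6-(4-hydroxy-3,5-dimethoxyphenyl)-2-[(2S,3S)-2-(4-hydroxy-3-methoxyphenyl)-3-(hydroxymethyl)-7-methoxy-2,3-dihydro-1-benzofuran-5-yl]-3,7-dioxabicyclo[3.3.0]octane (CNP0126146.1)
Conditions: H2 (1 atm), Pd/C (10%), EtOAc, rt
Reagents that add atoms: none
Why: Hydrogenolysis of the aryl benzyl ether, which at 1 atm in a neutral solvent is much faster than cleavage of the ring benzylic ethers; the reaction is stopped when 28 is consumed.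

## Compound list

1 | vanillin (4-hydroxy-3-methoxybenzaldehyde) | COc1cc(C=O)ccc1O | starting material
2 | 4-formyl-2-methoxyphenyl methanesulfonate | COc1cc(C=O)ccc1OS(C)(=O)=O | intermediate
3 | 4-(hydroxymethyl)-2-methoxyphenyl methanesulfonate | COc1cc(CO)ccc1OS(C)(=O)=O | intermediate
4 | methyl vanillate (methyl 4-hydroxy-3-methoxybenzoate) | COC(=O)c1ccc(O)c(OC)c1 | starting material
5 | methyl 4-hydroxy-3-iodo-5-methoxybenzoate | COC(=O)c1cc(I)c(O)c(OC)c1 | intermediate
6 | methyl 3-iodo-5-methoxy-4-{[3-methoxy-4-(methylsulfonyloxy)phenyl]methoxy}benzoate | COC(=O)c1cc(I)c(OCc2ccc(OS(C)(=O)=O)c(OC)c2)c(OC)c1 | intermediate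
7 | methyl 3-methoxy-5-(2-methoxy-2-oxoethyl)-4-{[3-methoxy-4-(methylsulfonyloxy)phenyl]methoxy}benzoate | COC(=O)Cc1cc(C(=O)OC)cc(OC)c1OCc1ccc(OS(C)(=O)=O)c(OC)c1 | intermediate
8 | methyl 3-(1-diazo-2-methoxy-2-oxoethyl)-5-methoxy-4-{[3-methoxy-4-(methylsulfonyloxy)phenyl]methoxy}benzoate | COC(=O)C(=[N+]=[N-])c1cc(C(=O)OC)cc(OC)c1OCc1ccc(OS(C)(=O)=O)c(OC)c1 | intermediate
9 | dimethyl (2S,3R)-7-methoxy-2-[3-methoxy-4-(methylsulfonyloxy)phenyl]-2,3-dihydro-1-benzofuran-3,5-dicarboxylate (2,3-cis) | COc1cc([C@H]2Oc3c(OC)cc(C(=O)OC)cc3[C@H]2C(=O)OC)ccc1OS(C)(=O)=O | intermediate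
10 | 4-[(2S,3S)-3,5-bis(hydroxymethyl)-7-methoxy-2,3-dihydro-1-benzofuran-2-yl]-2-methoxyphenyl methanesulfonate | COc1cc([C@H]2Oc3c(OC)cc(CO)cc3[C@H]2CO)ccc1OS(C)(=O)=O | intermediate
11 | 4-[(2S,3S)-5-formyl-3-(hydroxymethyl)-7-methoxy-2,3-dihydro-1-benzofuran-2-yl]-2-methoxyphenyl methanesulfonate | COc1cc([C@H]2Oc3c(OC)cc(C=O)cc3[C@H]2CO)ccc1OS(C)(=O)=O | intermediate
12 | 4-[(2S,3S)-3-{[tert-butyl(dimethyl)silyl]oxymethyl}-5-formyl-7-methoxy-2,3-dihydro-1-benzofuran-2-yl]-2-methoxyphenyl methanesulfonate | COc1cc([C@H]2Oc3c(OC)cc(C=O)cc3[C@H]2CO[Si](C)(C)C(C)(C)C)ccc1OS(C)(=O)=O | intermediate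
13 | syringaldehyde (4-hydroxy-3,5-dimethoxybenzaldehyde) | COc1cc(C=O)cc(OC)c1O | starting material
14 | 4-(benzyloxy)-3,5-dimethoxybenzaldehyde | COc1cc(C=O)cc(OC)c1OCc1ccccc1 | intermediate
15 | (E)-4-[4-(benzyloxy)-3,5-dimethoxyphenyl]but-3-enoic acid | OC(=O)C/C=C/c1cc(OC)c(OCc2ccccc2)c(OC)c1 | intermediate
16 | (S)-4-benzyl-1,3-oxazolidin-2-one | O=C1OC[C@H](Cc2ccccc2)N1 | starting material
17 | mixed anhydride of 15 with pivalic acid (not isolated) | CC(C)(C)C(=O)OC(=O)C/C=C/c1cc(OC)c(OCc2ccccc2)c(OC)c1 | intermediate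
18 | (S)-4-benzyl-3-{(E)-4-[4-(benzyloxy)-3,5-dimethoxyphenyl]but-3-enoyl}-1,3-oxazolidin-2-one | O=C1OC[C@H](Cc2ccccc2)N1C(=O)C/C=C/c1cc(OC)c(OCc2ccccc2)c(OC)c1 | intermediate
19 | (Z)-dibutylboron dienolate of 18 (not isolated) | CCCCB(CCCC)O/C(=C\C=C\c1cc(OC)c(OCc2ccccc2)c(OC)c1)N1C(=O)OC[C@@H]1Cc1ccccc1 | intermediate
20 | (4S)-4-benzyl-3-[(2S,3S)-2-{(E)-2-[Syr(Bn)]ethenyl}-3-hydroxy-3-(DBF)propanoyl]-1,3-oxazolidin-2-one (syn aldol adduct) | COc1cc([C@H]2Oc3c(OC)cc([C@@H](O)[C@@H](C(=O)N4C(=O)OC[C@@H]4Cc4ccccc4)/C=C/c4cc(OC)c(OCc5ccccc5)c(OC)c4)cc3[C@H]2CO[Si](C)(C)C(C)(C)C)ccc1OS(C)(=O)=O | intermediate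
21 | (1S,2R)-2-{(E)-2-[Syr(Bn)]ethenyl}-1-(DBF)propane-1,3-diol | COc1cc([C@H]2Oc3c(OC)cc([C@@H](O)[C@@H](CO)/C=C/c4cc(OC)c(OCc5ccccc5)c(OC)c4)cc3[C@H]2CO[Si](C)(C)C(C)(C)C)ccc1OS(C)(=O)=O | intermediate
22 | (1S,2R,3E)-2-{[tert-butyl(dimethyl)silyl]oxymethyl}-4-[Syr(Bn)]-1-(DBF)but-3-en-1-ol | COc1cc([C@H]2Oc3c(OC)cc([C@@H](O)[C@@H](CO[Si](C)(C)C(C)(C)C)/C=C/c4cc(OC)c(OCc5ccccc5)c(OC)c4)cc3[C@H]2CO[Si](C)(C)C(C)(C)C)ccc1OS(C)(=O)=O | intermediate
23 | (1S,2R,3E)-2-{[tert-butyl(dimethyl)silyl]oxymethyl}-1-(methoxymethoxy)-4-[Syr(Bn)]-1-(DBF)but-3-ene (MOM ether of 22) | COc1cc([C@H]2Oc3c(OC)cc([C@@H](OCOC)[C@@H](CO[Si](C)(C)C(C)(C)C)/C=C/c4cc(OC)c(OCc5ccccc5)c(OC)c4)cc3[C@H]2CO[Si](C)(C)C(C)(C)C)ccc1OS(C)(=O)=O | intermediate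
24 | oxocarbenium ion: 23 with the OCH2OCH3 group replaced by O(+)=CH2 (not isolated) | COc1cc([C@H]2Oc3c(OC)cc([C@@H]([O+]=C)[C@@H](CO[Si](C)(C)C(C)(C)C)/C=C/c4cc(OC)c(OCc5ccccc5)c(OC)c4)cc3[C@H]2CO[Si](C)(C)C(C)(C)C)ccc1OS(C)(=O)=O | intermediate
25 | benzylic cation: 2-(DBF)-3-{[tert-butyl(dimethyl)silyl]oxymethyl}-4-{[Syr(Bn)]methyliumyl}tetrahydrofuran, 2,3-trans-3,4-cis (not isolated) | COc1cc([C@H]2Oc3c(OC)cc([C@H]4OC[C@H]([CH+]c5cc(OC)c(OCc6ccccc6)c(OC)c5)[C@@H]4CO[Si](C)(C)C(C)(C)C)cc3[C@H]2CO[Si](C)(C)C(C)(C)C)ccc1OS(C)(=O)=O | intermediate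
26 | (1R,2S,5R,6S)-2-(DBF)-6-[Syr(Bn)]-3,7-dioxabicyclo[3.3.0]octane | COc1cc([C@H]2Oc3c(OC)cc([C@H]4OC[C@H]5[C@@H]4CO[C@@H]5c4cc(OC)c(OCc6ccccc6)c(OC)c4)cc3[C@H]2CO[Si](C)(C)C(C)(C)C)ccc1OS(C)(=O)=O | intermediate
27 | (1R,2S,5R,6S)-6-[Syr(Bn)]-2-[(2S,3S)-3-{[tert-butyl(dimethyl)silyl]oxymethyl}-2-(4-hydroxy-3-methoxyphenyl)-7-methoxy-2,3-dihydro-1-benzofuran-5-yl]-3,7-dioxabicyclo[3.3.0]octane | COc1cc([C@H]2Oc3c(OC)cc([C@H]4OC[C@H]5[C@@H]4CO[C@@H]5c4cc(OC)c(OCc6ccccc6)c(OC)c4)cc3[C@H]2CO[Si](C)(C)C(C)(C)C)ccc1O | intermediate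
28 | (1R,2S,5R,6S)-6-[Syr(Bn)]-2-[(2S,3S)-2-(4-hydroxy-3-methoxyphenyl)-3-(hydroxymethyl)-7-methoxy-2,3-dihydro-1-benzofuran-5-yl]-3,7-dioxabicyclo[3.3.0]octane | COc1cc([C@H]2Oc3c(OC)cc([C@H]4OC[C@H]5[C@@H]4CO[C@@H]5c4cc(OC)c(OCc6ccccc6)c(OC)c4)cc3[C@H]2CO)ccc1O | intermediate
29 | (1R,2S,5R,6S)-6-(4-hydroxy-3,5-dimethoxyphenyl)-2-[(2S,3S)-2-(4-hydroxy-3-methoxyphenyl)-3-(hydroxymethyl)-7-methoxy-2,3-dihydro-1-benzofuran-5-yl]-3,7-dioxabicyclo[3.3.0]octane (CNP0126146.1) | COc1cc([C@H]2Oc3c(OC)cc([C@H]4OC[C@H]5[C@@H]4CO[C@@H]5c4cc(OC)c(O)c(OC)c4)cc3[C@H]2CO)ccc1O | target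

## Step count and least certain steps

Total: 21 steps. Longest linear sequence: 17 steps from vanillin 1 (steps 1, 2, 4 to 10, 14 to 21). The branch from methyl vanillate 4 has 16 steps to 29 and the branch from syringaldehyde 13 has 11.

Step 18 (key step).
- What may go wrong: the Lewis acid may ionise the benzylic C2–O3 bond instead of the acetal bond, with loss of the C2 configuration or elimination towards a diene. The silyl ether oxygen may add to the oxocarbenium carbon before the alkene does, giving a six-membered formal that can reopen at either oxygen and so scramble the regiochemistry of the cascade. Bonding of C4 to C6 may start a 2-oxonia-Cope shift. Ring B may close, or reopen and close again, with the aryl group endo, which erodes the C6 configuration.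
- Fallback (sets out from 12 and 14, returns at 26; every operation is of known type): the bicycle is assembled by conjugate addition–aldol on a chiral butenolide and closed by benzylic etherification, without any oxocarbenium–alkene step. Aldehyde 14 is converted with propane-1,3-dithiol and BF3·OEt2 into 2-[4-(benzyloxy)-3,5-dimethoxyphenyl]-1,3-dithiane F1. Its 2-lithio derivative (n-BuLi, THF, −78 °C) is added to the commercial (5R)-5-(menthyloxy)furan-2(5H)-one A3, and the lactone enolate is trapped with 12 to give the trans,trans-lactone F2, which holds C1 and C5 in the required sense. MeI and CaCO3 in aqueous MeCN free the ketone F3. LiBH4 reduces ketone, lactone and acetal carbon, with loss of menthol, to the tetraol F4. Camphorsulfonic acid in CH2Cl2 then closes both tetrahydrofuran rings by capture of the two benzylic cations by the primary alcohols, the aryl groups settling exo, and gives 26. The mesylate again guards the cis ring in the acid step; in this sequence C2 and C6 are set by equilibration and not by an auxiliary.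

Step 7.
- What may go wrong: loss of cis selectivity and of enantioselectivity, because the C–H bond to be attacked is deactivated by the mesyloxy group and the ether is crowded by the neighbouring methoxy group, which makes the insertion later and less ordered; epimerisation at C3' during isolation.
- Fallback (sets out from 5, returns at 9): the insertion is run on a 4-alkoxybenzyl ether, the substitution pattern for which it is best documented, and the mesylate is introduced afterwards. Mitsunobu etherification of 5 with commercial 4-(benzyloxy)-3-methoxybenzyl alcohol gives the aryl iodide F5. Zinc enolate coupling and diazo transfer as in steps 5 and 6 give the aryl acetate F6 and the diazo ester F7. The insertion gives the cis diester F8. Hydrogenolysis of the aryl benzyl ether (H2, Pd/C, EtOAc) gives the phenol F9, and MsCl with Et3N at 0 °C gives 9.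

Step 14.
- What may go wrong: incomplete enolisation, or reaction of the dienolate at its γ-carbon with the electron-rich and therefore sluggish aldehyde; migration of the double bond into conjugation with the imide; retro-aldol cleavage during work-up.
- Fallback (sets out from 16 and 12, returns at 20): the aldol is run with the simpler crotonyl imide and the aryl group is attached afterwards by metathesis. Oxazolidinone 16 is acylated (n-BuLi, crotonyl chloride) to (S)-4-benzyl-3-[(E)-but-2-enoyl]-1,3-oxazolidin-2-one F10. Its boron dienolate (Bu2BOTf, Et3N) adds 12 at the α-carbon to give the syn α-vinyl adduct F11. Cross-metathesis of F11 with 4-(benzyloxy)-3,5-dimethoxystyrene F12 (from 14 and Ph3P=CH2) under the second-generation Hoveyda–Grubbs catalyst, with loss of ethene, gives the (E)-styrene 20.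

Step 5.
- What may go wrong: slow transmetalation at the ortho-alkoxy-substituted arylpalladium intermediate with competing protodehalogenation, or self-condensation of the zinc enolate before it couples.
- Fallback (sets out from 6, returns at 7): malonate arylation followed by dealkoxycarbonylation. CuI, picolinic acid and Cs2CO3 in dioxane couple 6 with dimethyl malonate to the aryl malonate F13. LiCl in wet DMSO at 130 °C (Krapcho reaction) removes one ester group and gives 7.

## Further compounds

F1 | step 18 | 2-[4-(benzyloxy)-3,5-dimethoxyphenyl]-1,3-dithiane | COc1cc(C2SCCCS2)cc(OC)c1OCc1ccccc1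
F2 | step 18 | 4-{2-[4-(benzyloxy)-3,5-dimethoxyphenyl]-1,3-dithian-2-yl}-3-[hydroxy(DBF)methyl]-5-[(1R,2S,5R)-menthyloxy]dihydrofuran-2(3H)-one, 3,4-trans-4,5-trans, carbinol epimers | O=C1O[C@@H](O[C@@H]2C[C@H](C)CC[C@H]2C(C)C)[C@H](C2(SCCCS2)c2cc(OC)c(OCc3ccccc3)c(OC)c2)[C@H]1C(O)c1cc(OC)c2O[C@H](c3ccc(OS(C)(=O)=O)c(OC)c3)[C@H](CO[Si](C)(C)C(C)(C)C)c2c1
F3 | step 18 | 4-[4-(benzyloxy)-3,5-dimethoxybenzoyl]-3-[hydroxy(DBF)methyl]-5-[(1R,2S,5R)-menthyloxy]dihydrofuran-2(3H)-one, 3,4-trans-4,5-trans, carbinol epimers | O=C1O[C@@H](O[C@@H]2C[C@H](C)CC[C@H]2C(C)C)[C@H](C(=O)c2cc(OC)c(OCc3ccccc3)c(OC)c2)[C@H]1C(O)c1cc(OC)c2O[C@H](c3ccc(OS(C)(=O)=O)c(OC)c3)[C@H](CO[Si](C)(C)C(C)(C)C)c2c1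
F4 | step 18 | (2R,3R)-2-{[4-(benzyloxy)-3,5-dimethoxyphenyl](hydroxy)methyl}-3-[(DBF)(hydroxy)methyl]butane-1,4-diol, benzylic carbinols as epimer mixtures | OC[C@H](C(O)c1cc(OC)c(OCc2ccccc2)c(OC)c1)[C@H](CO)C(O)c1cc(OC)c2O[C@H](c3ccc(OS(C)(=O)=O)c(OC)c3)[C@H](CO[Si](C)(C)C(C)(C)C)c2c1
F5 | step 7 | methyl 4-{[4-(benzyloxy)-3-methoxyphenyl]methoxy}-3-iodo-5-methoxybenzoate | COC(=O)c1cc(I)c(OCc2ccc(OCc3ccccc3)c(OC)c2)c(OC)c1
F6 | step 7 | methyl 4-{[4-(benzyloxy)-3-methoxyphenyl]methoxy}-3-methoxy-5-(2-methoxy-2-oxoethyl)benzoate | COC(=O)Cc1cc(C(=O)OC)cc(OC)c1OCc1ccc(OCc2ccccc2)c(OC)c1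
F7 | step 7 | methyl 4-{[4-(benzyloxy)-3-methoxyphenyl]methoxy}-3-(1-diazo-2-methoxy-2-oxoethyl)-5-methoxybenzoate | COC(=O)C(=[N+]=[N-])c1cc(C(=O)OC)cc(OC)c1OCc1ccc(OCc2ccccc2)c(OC)c1
F8 | step 7 | dimethyl (2S,3R)-2-[4-(benzyloxy)-3-methoxyphenyl]-7-methoxy-2,3-dihydro-1-benzofuran-3,5-dicarboxylate (2,3-cis) | COc1cc([C@H]2Oc3c(OC)cc(C(=O)OC)cc3[C@H]2C(=O)OC)ccc1OCc1ccccc1
F9 | step 7 | dimethyl (2S,3R)-2-(4-hydroxy-3-methoxyphenyl)-7-methoxy-2,3-dihydro-1-benzofuran-3,5-dicarboxylate (2,3-cis) | COc1cc([C@H]2Oc3c(OC)cc(C(=O)OC)cc3[C@H]2C(=O)OC)ccc1O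
F10 | step 14 | (S)-4-benzyl-3-[(E)-but-2-enoyl]-1,3-oxazolidin-2-one | C/C=C/C(=O)N1C(=O)OC[C@@H]1Cc1ccccc1
F11 | step 14 | (4S)-4-benzyl-3-[(2S,3S)-2-ethenyl-3-hydroxy-3-(DBF)propanoyl]-1,3-oxazolidin-2-one | COc1cc([C@H]2Oc3c(OC)cc([C@@H](O)[C@@H](C(=O)N4C(=O)OC[C@@H]4Cc4ccccc4)C=C)cc3[C@H]2CO[Si](C)(C)C(C)(C)C)ccc1OS(C)(=O)=O
F12 | step 14 | 4-(benzyloxy)-3,5-dimethoxystyrene | C=Cc1cc(OC)c(OCc2ccccc2)c(OC)c1
F13 | step 5 | dimethyl 2-{3-methoxy-5-(methoxycarbonyl)-2-{[3-methoxy-4-(methylsulfonyloxy)phenyl]methoxy}phenyl}propanedioate | COC(=O)C(C(=O)OC)c1cc(C(=O)OC)cc(OC)c1OCc1ccc(OS(C)(=O)=O)c(OC)c1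
A1 | alternative 1 | methyl 2-diazo-2-{2-{[4-(benzyloxy)-3-methoxyphenyl]methoxy}-3-methoxy-5-[(1R,2S,5R,6S)-6-(4-benzyloxy-3,5-dimethoxyphenyl)-3,7-dioxabicyclo[3.3.0]oct-2-yl]phenyl}acetate | COC(=O)C(=[N+]=[N-])c1cc([C@H]2OC[C@H]3[C@@H]2CO[C@@H]3c2cc(OC)c(OCc3ccccc3)c(OC)c2)cc(OC)c1OCc1ccc(OCc2ccccc2)c(OC)c1
A2 | alternative 1 | methyl cis-2-[4-(benzyloxy)-3-methoxyphenyl]-7-methoxy-5-[(1R,2S,5R,6S)-6-(4-benzyloxy-3,5-dimethoxyphenyl)-3,7-dioxabicyclo[3.3.0]oct-2-yl]-2,3-dihydro-1-benzofuran-3-carboxylate | COc1cc([C@H]2Oc3c(OC)cc([C@H]4OC[C@H]5[C@@H]4CO[C@@H]5c4cc(OC)c(OCc6ccccc6)c(OC)c4)cc3[C@H]2C(=O)OC)ccc1OCc1ccccc1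
A3 | alternative 2 | (5R)-5-[(1R,2S,5R)-menthyloxy]furan-2(5H)-one | O=C1C=C[C@H](O[C@@H]2C[C@H](C)CC[C@H]2C(C)C)O1
A4 | alternative 2 | 2-[4-(benzyloxy)-3,5-dimethoxyphenyl]-1,3-dithiane | COc1cc(C2SCCCS2)cc(OC)c1OCc1ccccc1
A5 | alternative 2 | (2S,3S)-2-[4-(benzyloxy)-3-methoxyphenyl]-3-{[tert-butyl(dimethyl)silyl]oxymethyl}-7-methoxy-2,3-dihydro-1-benzofuran-5-carbaldehyde | COc1cc([C@H]2Oc3c(OC)cc(C=O)cc3[C@H]2CO[Si](C)(C)C(C)(C)C)ccc1OCc1ccccc1
A6 | alternative 2 | trans,trans-menthyloxy lactone from A3, A4 and A5 (carbinol drawn as one epimer) | O=C1O[C@@H](O[C@@H]2C[C@H](C)CC[C@H]2C(C)C)[C@H](C2(SCCCS2)c2cc(OC)c(OCc3ccccc3)c(OC)c2)[C@H]1[C@H](O)c1cc(OC)c2O[C@H](c3ccc(OCc4ccccc4)c(OC)c3)[C@H](CO[Si](C)(C)C(C)(C)C)c2c1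
A7 | alternative 3 | (2R,3R)-2-(4-hydroxy-3-methoxybenzyl)-3-(4-hydroxy-3,5-dimethoxybenzyl)butane-1,4-diol | COc1cc(C[C@@H](CO)[C@H](CO)Cc2cc(OC)c(O)c(OC)c2)ccc1O
A8 | alternative 3 | (+)-medioresinol | COc1cc([C@H]2OC[C@H]3[C@@H]2CO[C@@H]3c2cc(OC)c(O)c(OC)c2)ccc1O
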